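**Retrosynthetic overview**

1. The target is the C7 prenyl ether of 5,7-dihydroxy-2-(4-hydroxyphenoxy)chromone. The prenyl O–C bond is made last, on the most acidic hydroxyl, after hydrogenolysis of three benzyl ethers.
2. The strategy rests on the substitution of ring A: O1 sits on C8a, the C4 carbonyl on the adjacent C4a, and the C5 oxygen on the next carbon. A 3-alkoxybenzyne gives this contiguous pattern when it inserts into the C–O bond of a carboxylic acid.
3. Key disconnection: O1–C8a, C4–C4a and O1–C2, leading to 3,5-bis(benzyloxy)benzyne (from its 2-silylaryl triflate) and 3-[4-(benzyloxy)phenoxy]propiolic acid.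
4. The silyl triflate comes from 3,5-bis(benzyloxy)phenol by carbamate-directed ortho-silylation; the acid comes from 4-(benzyloxy)phenol, trichloroethylene and CO2.
5. Ring order: ring A and the hydroquinone ring are bought; ring C (the pyranone) is the only ring formed, in the key step.

Key step: step 6

Remark: benzyl ethers are used as the phenol protecting groups, because the C2 aryloxy group of the chromone is a vinylogous carbonate that can exchange with water or alcohols under the acid that acetal-type groups require, whereas neutral hydrogenolysis spares it; 3,5-bis(benzyloxy)phenol and 4-(benzyloxy)phenol are taken as purchased.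

**Route**

Step 1
Reactants: 1 3,5-bis(benzyloxy)phenol
Product: 2 3,5-bis(benzyloxy)phenyl N-(propan-2-yl)carbamate
Conditions: isopropyl isocyanate (1.5 equiv), Et3N (0.2 equiv), CH2Cl2, rt
Reagents that add atoms: isopropyl isocyanate, CC(C)N=C=O
Why: Amine-catalysed addition of the phenol to the isocyanate (carbamoylation) installs an N–H carbamate that directs the lithiation of step 2 and can later be removed by elimination.

Step 2
Reactants: 2 3,5-bis(benzyloxy)phenyl N-(propan-2-yl)carbamate
Product: 6 3,5-bis(benzyloxy)-2-(trimethylsilyl)phenyl N-(propan-2-yl)carbamate, via N-silyl carbamate 3 (not isolated), via aryllithium 4 (not isolated), via disilyl carbamate 5 (not isolated)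
Conditions: TBSOTf (1.1 equiv), TMEDA, Et2O, 0 °C to rt; n-BuLi (2.1 equiv), TMEDA, −78 °C; TMSCl, −78 °C to rt; aq. NaHSO4 work-up
Reagents that add atoms: chlorotrimethylsilane, C[Si](C)(C)Cl
Why: After in situ N-silylation of the carbamate, directed ortho-metalation should occur at the carbon flanked by the carbamate and a benzyloxy group (the two such carbons are equivalent), the aryllithium is trapped by TMSCl, and the N-silyl group is hydrolysed on work-up.

Step 3
Reactants: 6 3,5-bis(benzyloxy)-2-(trimethylsilyl)phenyl N-(propan-2-yl)carbamate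
Product: 8 3,5-bis(benzyloxy)-2-(trimethylsilyl)phenyl trifluoromethanesulfonate, via silyl phenol 7 (not isolated)
Conditions: DBU (1.5 equiv), Et2NH (1.25 equiv), MeCN, 40 °C; then PhNTf2 (1.5 equiv), rt
Reagents that add atoms: N-phenylbis(trifluoromethanesulfonimide), FC(F)(F)S(=O)(=O)N(c1ccccc1)S(=O)(=O)C(F)(F)F
Why: DBU deprotonates the carbamate N–H so that isopropyl isocyanate is expelled (E1cB carbamate cleavage) and scavenged by diethylamine as a urea, and the phenoxide so freed is O-sulfonylated in the same flask by PhNTf2.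

Step 4
Reactants: 9 4-(benzyloxy)phenol; 10 trichloroethylene
Product: 11 1-(benzyloxy)-4-{[(E)-1,2-dichloroethenyl]oxy}benzene
Conditions: K2CO3 (1.5 equiv), DMF, 70 °C
Reagents that add atoms: none
Why: The phenoxide replaces one vinylic chloride of trichloroethylene (net nucleophilic vinylic substitution), which should give the E-dichlorovinyl aryl ether, and the benzyl ether is inert to K2CO3.

Step 5
Reactants: 11 1-(benzyloxy)-4-{[(E)-1,2-dichloroethenyl]oxy}benzene
Product: 15 3-[4-(benzyloxy)phenoxy]prop-2-ynoic acid, via chloroalkynyl ether 12 (not isolated), via lithium acetylide 13 (not isolated), via lithium carboxylate 14 (not isolated)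
Conditions: n-BuLi (2.3 equiv), THF, −78 to −40 °C; CO2 (dry gas), −78 to 0 °C; cold 1 M HCl to pH 3 at 0 °C, rapid extraction, concentration below 20 °C, used at once
Reagents that add atoms: carbon dioxide, O=C=O
Why: n-BuLi brings about dehydrochlorination to the chloroalkynyl ether and then chlorine–lithium exchange to the lithium aryloxyacetylide, which is carboxylated by CO2 (acetylide carboxylation), and the cold, brief acidification takes account of the sensitivity of the ynol-ether acid.

Step 6
Reactants: 8 3,5-bis(benzyloxy)-2-(trimethylsilyl)phenyl trifluoromethanesulfonate; 15 3-[4-(benzyloxy)phenoxy]prop-2-ynoic acid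
Product: 18 5,7-bis(benzyloxy)-2-[4-(benzyloxy)phenoxy]-4H-chromen-4-one, via aryne 16 (not isolated), via hydroxyaryl ynone 17 (not isolated)
Conditions: 8 (1.5 equiv), CsF (4 equiv), dry THF, sealed tube, 100 °C
Reagents that add atoms: none
Why: Fluoride removes the trimethylsilyl group of 8 and triflate departs to give aryne 16 while the acid is present as its cesium carboxylate; the carboxylate oxygen adds to the aryne carbon remote from the flanking benzyloxy group (future C8a), the aryl anion so placed next to that benzyloxy group (future C4a) attacks the ester carbonyl just formed, and the four-membered alkoxide opens to the 2-acylphenoxide, a net insertion of the aryne into the carboxyl C–O bond. The closest known reaction type is the fluoride-mediated insertion of arynes into carboxylic acids to give 2-hydroxyaryl ketones, which with arylpropiolic acids runs on to flavones; the present acid is the ynol-ether member of that substrate class. Ring C then closes by 6-endo-dig oxa-Michael addition of the phenoxide of 17 to the alkyne carbon that carries the aryloxy group, forming O1–C2, and the proton of the acid ends on C3. No stereocenter is formed. The step needs regioselective capture of the aryne, secured by the inductively withdrawing alkoxy group beside the triple bond, which directs the oxygen nucleophile to the distal carbon, and it needs 6-endo over 5-exo closure, secured by the polarization of the ynone, which makes the oxygen-bearing β-carbon the electrophilic site.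

Step 7
Reactants: 18 5,7-bis(benzyloxy)-2-[4-(benzyloxy)phenoxy]-4H-chromen-4-one
Product: 19 5,7-dihydroxy-2-(4-hydroxyphenoxy)-4H-chromen-4-one
Conditions: H2 (1 atm), Pd/C (10 wt%), EtOAc/THF, rt
Reagents that add atoms: none
Why: Hydrogenolysis of the three aryl benzyl ethers over Pd/C is neutral, so the C2 aryloxy linkage and the electron-rich C2–C3 double bond of the chromone should remain untouched.

Step 8
Reactants: 19 5,7-dihydroxy-2-(4-hydroxyphenoxy)-4H-chromen-4-one; 20 prenyl bromide (1-bromo-3-methylbut-2-ene)
Product: 21 5-hydroxy-2-(4-hydroxyphenoxy)-7-[(3-methylbut-2-en-1-yl)oxy]-4H-chromen-4-one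
Conditions: 20 (1.05 equiv), KHCO3 (1.5 equiv), DMF, rt
Reagents that add atoms: none
Why: In this Williamson etherification under a weak base the C7 hydroxyl, para to the C4 carbonyl, is the most acidic and is the one ionised by KHCO3, whereas the C5 hydroxyl is tied up in a hydrogen bond to the carbonyl and the C4' hydroxyl is an ordinary phenol, so one equivalent of the allylic bromide should alkylate O7.

**Compound list**

1 | 3,5-bis(benzyloxy)phenol | Oc1cc(OCc2ccccc2)cc(OCc2ccccc2)c1 | starting material
2 | 3,5-bis(benzyloxy)phenyl N-(propan-2-yl)carbamate | CC(C)NC(=O)Oc1cc(OCc2ccccc2)cc(OCc2ccccc2)c1 | intermediate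
3 | 3,5-bis(benzyloxy)phenyl N-(tert-butyldimethylsilyl)-N-(propan-2-yl)carbamate | CC(C)N(C(=O)Oc1cc(OCc2ccccc2)cc(OCc2ccccc2)c1)[Si](C)(C)C(C)(C)C | intermediate (not isolated)
4 | [2,4-bis(benzyloxy)-6-{[(tert-butyldimethylsilyl)(propan-2-yl)carbamoyl]oxy}phenyl]lithium | CC(C)N(C(=O)Oc1cc(OCc2ccccc2)cc(OCc2ccccc2)c1[Li])[Si](C)(C)C(C)(C)C | intermediate (not isolated)
5 | 3,5-bis(benzyloxy)-2-(trimethylsilyl)phenyl N-(tert-butyldimethylsilyl)-N-(propan-2-yl)carbamate | CC(C)N(C(=O)Oc1cc(OCc2ccccc2)cc(OCc2ccccc2)c1[Si](C)(C)C)[Si](C)(C)C(C)(C)C | intermediate (not isolated)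
6 | 3,5-bis(benzyloxy)-2-(trimethylsilyl)phenyl N-(propan-2-yl)carbamate | CC(C)NC(=O)Oc1cc(OCc2ccccc2)cc(OCc2ccccc2)c1[Si](C)(C)C | intermediate
7 | 3,5-bis(benzyloxy)-2-(trimethylsilyl)phenol | Oc1cc(OCc2ccccc2)cc(OCc2ccccc2)c1[Si](C)(C)C | intermediate (not isolated)
8 | 3,5-bis(benzyloxy)-2-(trimethylsilyl)phenyl trifluoromethanesulfonate | C[Si](C)(C)c1c(OCc2ccccc2)cc(OCc2ccccc2)cc1OS(=O)(=O)C(F)(F)F | intermediate
9 | 4-(benzyloxy)phenol | Oc1ccc(OCc2ccccc2)cc1 | starting material
10 | trichloroethylene (1,1,2-trichloroethene) | ClC=C(Cl)Cl | starting material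
11 | 1-(benzyloxy)-4-{[(E)-1,2-dichloroethenyl]oxy}benzene | Cl/C=C(/Cl)Oc1ccc(OCc2ccccc2)cc1 | intermediate
12 | 1-(benzyloxy)-4-[(chloroethynyl)oxy]benzene | ClC#COc1ccc(OCc2ccccc2)cc1 | intermediate (not isolated)
13 | {[4-(benzyloxy)phenoxy]ethynyl}lithium | [Li]C#COc1ccc(OCc2ccccc2)cc1 | intermediate (not isolated)
14 | lithium 3-[4-(benzyloxy)phenoxy]prop-2-ynoate | [Li+].[O-]C(=O)C#COc1ccc(OCc2ccccc2)cc1 | intermediate (not isolated)
15 | 3-[4-(benzyloxy)phenoxy]prop-2-ynoic acid | OC(=O)C#COc1ccc(OCc2ccccc2)cc1 | intermediate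
16 | 3,5-bis(benzyloxy)-1,2-didehydrobenzene (3,5-bis(benzyloxy)benzyne) | O(Cc1ccccc1)C1=CC(OCc2ccccc2)=CC#C1 | intermediate (not isolated)
17 | 1-[2,4-bis(benzyloxy)-6-hydroxyphenyl]-3-[4-(benzyloxy)phenoxy]prop-2-yn-1-one | O=C(C#COc1ccc(OCc2ccccc2)cc1)c1c(O)cc(OCc2ccccc2)cc1OCc1ccccc1 | intermediate (not isolated)
18 | 5,7-bis(benzyloxy)-2-[4-(benzyloxy)phenoxy]-4H-chromen-4-one | O=c1cc(Oc2ccc(OCc3ccccc3)cc2)oc2cc(OCc3ccccc3)cc(OCc3ccccc3)c12 | intermediate
19 | 5,7-dihydroxy-2-(4-hydroxyphenoxy)-4H-chromen-4-one | O=c1cc(Oc2ccc(O)cc2)oc2cc(O)cc(O)c12 | intermediate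
20 | prenyl bromide (1-bromo-3-methylbut-2-ene) | CC(C)=CCBr | starting material
21 | 5-hydroxy-2-(4-hydroxyphenoxy)-7-[(3-methylbut-2-en-1-yl)oxy]-4H-chromen-4-one | CC(C)=CCOc1cc(O)c2c(=O)cc(Oc3ccc(O)cc3)oc2c1 | target

**Step count**

Total steps: 8. Longest linear sequence: 6 steps (steps 1, 2, 3, 6, 7, 8, from compound 1).

**Steps most likely to fail**

Step 6. The ynol-ether acid may be lost in the hot fluoride medium before the aryne captures it, by decarboxylation or by addition of fluoride or carboxylate to the alkyne. The aryl anion may also be protonated before the acyl shift, giving the aryl ester, and the aryloxy group may be displaced from C2 of the product by fluoride. The fallback brings in the aryloxy group last and keeps the fragile acid out of the aryne step. It sets out from 8: the same aryne is generated with CsF in THF in a sealed tube in the presence of acetic acid, whose insertion should give 1-[2,4-bis(benzyloxy)-6-hydroxyphenyl]ethan-1-one F1. Condensation of F1 with CS2 and KOtBu in THF should give 5,7-bis(benzyloxy)-4-hydroxy-2H-chromene-2-thione F2. S-Methylation with MeI and K2CO3 in acetone should give 5,7-bis(benzyloxy)-2-(methylsulfanyl)-4H-chromen-4-one F3, and oxidation with mCPBA in CH2Cl2 should give 5,7-bis(benzyloxy)-2-(methanesulfonyl)-4H-chromen-4-one F4. Addition–elimination of the phenoxide of 9 (K2CO3, DMF, rt) at C2 of F4 then comes back to the route at 18.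

Step 5. The free acid may decompose during acidification and concentration, by hydration of the ynol ether, decarboxylation or self-addition of the carboxyl group to the alkyne. The fallback sets out from 11. The lithium acetylide 13 is made as in step 5 but quenched with allyl chloroformate to give prop-2-en-1-yl 3-[4-(benzyloxy)phenoxy]prop-2-ynoate F5, a push–pull alkyne that should tolerate chromatography and storage. Allyl transfer with catalytic Pd(PPh3)4 and sodium 2-ethylhexanoate in EtOAc/CH2Cl2 at rt should precipitate sodium 3-[4-(benzyloxy)phenoxy]prop-2-ynoate F6 under neutral, water-free conditions. The dried salt is submitted to the conditions of step 6 with 8 and CsF and protonated by aqueous NH4Cl on work-up, so that the route is rejoined at 18 without the free acid being handled.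

Step 8. The alkylation may discriminate poorly between the C7 and C4' hydroxyls, run on to bis-ethers, or give C-prenylation at C6 or C8. The fallback replaces direct chemoselective alkylation by protecting-group differentiation and sets out from 19. Peracetylation (Ac2O, pyridine, DMAP) should give 4-{[5,7-bis(acetyloxy)-4-oxo-4H-chromen-2-yl]oxy}phenyl acetate F7. Thiophenol and imidazole in N-methylpyrrolidone at 0 °C should remove only the most activated acetate, at O7, to give 4-{[5-(acetyloxy)-7-hydroxy-4-oxo-4H-chromen-2-yl]oxy}phenyl acetate F8. A Mitsunobu reaction with 3-methylbut-2-en-1-ol (PPh3, DIAD, THF, 0 °C) should give 4-({5-(acetyloxy)-7-[(3-methylbut-2-en-1-yl)oxy]-4-oxo-4H-chromen-2-yl}oxy)phenyl acetate F9. Brief methanolysis of the two aryl acetates (catalytic K2CO3, MeOH, 0 °C) then arrives at 21.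

**Further compounds**

F1 | step 6 | 1-[2,4-bis(benzyloxy)-6-hydroxyphenyl]ethan-1-one | CC(=O)c1c(O)cc(OCc2ccccc2)cc1OCc1ccccc1
F2 | step 6 | 5,7-bis(benzyloxy)-4-hydroxy-2H-chromene-2-thione | S=c1cc(O)c2c(OCc3ccccc3)cc(OCc3ccccc3)cc2o1
F3 | step 6 | 5,7-bis(benzyloxy)-2-(methylsulfanyl)-4H-chromen-4-one | CSc1cc(=O)c2c(OCc3ccccc3)cc(OCc3ccccc3)cc2o1
F4 | step 6 | 5,7-bis(benzyloxy)-2-(methanesulfonyl)-4H-chromen-4-one | CS(=O)(=O)c1cc(=O)c2c(OCc3ccccc3)cc(OCc3ccccc3)cc2o1
F5 | step 5 | prop-2-en-1-yl 3-[4-(benzyloxy)phenoxy]prop-2-ynoate | C=CCOC(=O)C#COc1ccc(OCc2ccccc2)cc1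
F6 | step 5 | sodium 3-[4-(benzyloxy)phenoxy]prop-2-ynoate | [Na+].[O-]C(=O)C#COc1ccc(OCc2ccccc2)cc1
F7 | step 8 | 4-{[5,7-bis(acetyloxy)-4-oxo-4H-chromen-2-yl]oxy}phenyl acetate | CC(=O)Oc1ccc(Oc2cc(=O)c3c(OC(C)=O)cc(OC(C)=O)cc3o2)cc1
F8 | step 8 | 4-{[5-(acetyloxy)-7-hydroxy-4-oxo-4H-chromen-2-yl]oxy}phenyl acetate | CC(=O)Oc1ccc(Oc2cc(=O)c3c(OC(C)=O)cc(O)cc3o2)cc1
F9 | step 8 | 4-({5-(acetyloxy)-7-[(3-methylbut-2-en-1-yl)oxy]-4-oxo-4H-chromen-2-yl}oxy)phenyl acetate | CC(=O)Oc1ccc(Oc2cc(=O)c3c(OC(C)=O)cc(OCC=C(C)C)cc3o2)cc1
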